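## Retrosynthetic overview

- **Feature:** the C7 ketone of ring B is bonded directly to quaternary C8, the carbon that ring B (C5–C10) shares with the cyclobutane C8–C9–C14–C15. Cutting C7–C8 opens ring B to a C7 acyl radical and a C8=C15 methylcyclobutene that hangs on C9.
- **Bicyclic unit:** the methylbicyclo[3.2.0]heptene (cyclopentane C9, C11–C14 plus the cyclobutene) comes from a head-to-tail enone–propyne [2+2] on a C9-linked cyclopentenone (C9=C14–C13=O). The C13 carbinol is made by methylenation and convex-face hydration, because a methyl nucleophile would enter that same face and give the C13 epimer.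
- **Ring A source:** the cyclopentenone comes from aldol closure of a C9/C13 1,4-diketone. That diketone, with ring A and C5/C10 already correct, is cut out of (−)-sclareol by removing C14/C15 and then C8/C17.
- **Ring order and endgame:** A (chiral pool), cyclopentenone, cyclobutene, B (radical closure). The endgame is α-face oxygenation at C6, oxidation, α-face hydride to the axial 6β-alcohol, acetylation and desilylation.

Key step: step 13

Assumption: labdane numbering is used for every compound (α = face opposite the C10 methyl; exo = convex face of the bicyclo[3.2.0] unit, the one carrying H14 and C10), and commercial (−)-sclareol is taken as the normal-series enantiomer (5α-H, 10β-CH3) that ring A of the target requires.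

## Route

Step 1
Reactants: 1 (−)-sclareol
Product: 2 8α-hydroxy-14,15-dinorlabdan-13-one
Conditions: KMnO4 (4 equiv), acetone/H2O, 0 °C to rt
Reagents that add atoms: none
Why: Permanganate degradation of the vinyl carbinol (dihydroxylation, glycol cleavage, oxidative decarboxylation of the α-hydroxy acid) burns off C14 and C15 and leaves C13 as a methyl ketone, while the stereocentres C5, C8, C9 and C10 of the chiral-pool material are untouched.

Step 2
Reactants: 2 8α-hydroxy-14,15-dinorlabdan-13-one
Product: 3 14,15-dinorlabd-8(9)-en-13-one
Conditions: PPh3, I2 (1.2 equiv each), CH2Cl2, rt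
Reagents that add atoms: none
Why: PPh3/I2 dehydration of a tertiary alcohol runs through the alkoxyphosphonium salt and the C8 cation, and the acid released equilibrates the alkene isomers (and any cyclic enol ether formed from the hydroxy ketone) toward the tetrasubstituted Zaitsev alkene, erasing C8 and C9, which are rebuilt later.

Step 3
Reactants: 3 14,15-dinorlabd-8(9)-en-13-one
Product: 4 14,15-dinorlabd-8(9)-ene-7,13-dione
Conditions: CrO3, 3,5-dimethylpyrazole, CH2Cl2, −20 °C
Reagents that add atoms: chromium trioxide, O=[Cr](=O)=O
Why: Allylic oxidation with the CrO3–dimethylpyrazole complex should take the exposed ring methylene C7 rather than the side-chain methylene C11, which is wedged between C1 and the C10 methyl, and so gives the C7 enone.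

Step 4
Reactants: 4 14,15-dinorlabd-8(9)-ene-7,13-dione
Product: 6 ring A diketo acid (4-oxopentanoyl group on C10; CH2CO2H on C5; 5α-H; 10β-CH3), via seco-tetraketone 5 (not isolated)
Conditions: O3, CH2Cl2/MeOH, −78 °C; Me2S, −78 °C to rt; then NaIO4, THF/H2O, rt
Reagents that add atoms: ozone, [O-][O+]=O; sodium periodate, [Na+].[O-]I(=O)(=O)=O; water, O
Why: Ozonolysis of the only C=C bond followed by periodate cleavage of the resulting C7–C8 α-diketone excises C8 and C17, leaving C9 as a ketone and C7 at the acid level with C5 and C10 unchanged.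

Step 5
Reactants: 6 ring A diketo acid
Product: 8 cyclopentenone acid (3-oxocyclopent-1-enyl group on C10; C9=C14–C13=O), via aldol adduct 7 (not isolated)
Conditions: KOH (3 equiv), MeOH/H2O, reflux; then aq HCl
Reagents that add atoms: none
Why: Intramolecular aldol condensation of a 1,4-diketone, in which C10 is quaternary so the only enolate able to close an unstrained ring is that of the terminal methyl (the former C16, from here on C14), which attacks the C9 ketone and dehydrates to the 3-substituted cyclopentenone.

Step 6
Reactants: 8 cyclopentenone acid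
Product: 9 cyclopentenone methyl ester
Conditions: MeI, K2CO3, DMF, rt
Reagents that add atoms: iodomethane, CI
Why: SN2 O-alkylation of the carboxylate masks the acid for the ylide, silane and silyl triflate steps that follow.

Step 7
Reactants: 9 cyclopentenone methyl ester; 10 propyne
Product: 11 photoadduct, 6-methylbicyclo[3.2.0]hept-6-en-2-one carried at its C5 (= C9) on C10 of ring A (cis-fused; H14 cis to C10; C9 as in the target)
Conditions: propyne (about 20 equiv, condensed), hν (medium-pressure Hg lamp, uranium-glass filter, λ > 340 nm), CH2Cl2, −70 °C, stopped at partial conversion, 9 recycled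
Reagents that add atoms: propyne (10), CC#C
Why: In this triplet enone–alkyne [2+2] photocycloaddition the first bond should form between unhindered C14 and the CH terminus of propyne, and collapse of the tertiary C9 radical onto the α-methylvinyl radical puts methyl-bearing C8 on C9 (head-to-tail), while the cis fusion ties C14 to C9, C9 itself is set by attack on the enone face turned away from the C6 methylene in the rotamer that eclipses C9=C14 with the axial C10 methyl, and long-wavelength light limits the 1,3-acyl shift of the β,γ-unsaturated ketone.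

Step 8
Reactants: 11 photoadduct
Product: 12 C13 exocyclic methylene compound
Conditions: Ph3PCH3Br, KOt-Bu, THF, 0 °C to rt
Reagents that add atoms: methyltriphenylphosphonium bromide, C[P+](c1ccccc1)(c1ccccc1)c1ccccc1.[Br-]
Why: Wittig methylenation brings in C16 at the accessible cyclopentanone carbonyl, spares the methyl ester, and cannot scramble C14 because only the cis ring fusion is viable.

Step 9
Reactants: 12 C13 exocyclic methylene compound
Product: 14 C13 tertiary alcohol (OH exo and cis to H14; CH3 endo), via tertiary hydroperoxide 13 (not isolated)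
Conditions: Mn(dpm)3 (dpm = dipivaloylmethanate, 10 mol %), PhSiH3, O2 (1 atm), i-PrOH/CH2Cl2, 0 °C; then PPh3
Reagents that add atoms: dioxygen, O=O
Why: In this Mukaiyama hydration (metal-hydride hydrogen atom transfer, then O2 capture) the crowding-sensitive hydride donor should pick the open 1,1-disubstituted C13=C16 alkene over the trisubstituted cyclobutene walled in by ring A and the cyclopentane, and the tertiary C13 radical takes up O2 on the convex face, placing OH exo and C16 endo as in the target, the opposite of what a methyl nucleophile adding to ketone 11 from that same face would give.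

Step 10
Reactants: 14 C13 tertiary alcohol
Product: 15 C13 triethylsilyl ether methyl ester
Conditions: Et3SiOTf, 2,6-lutidine, CH2Cl2, −78 to 0 °C
Reagents that add atoms: triethylsilyl triflate, CC[Si](CC)(CC)OS(=O)(=O)C(F)(F)F
Why: Silyl triflate with a hindered base silylates the tertiary alcohol with retention and without acid that could harm the cyclobutene.

Step 11
Reactants: 15 C13 triethylsilyl ether methyl ester
Product: 16 C7 carboxylic acid
Conditions: LiOH, THF/MeOH/H2O, 50 °C; then cold dilute HCl to pH 4
Reagents that add atoms: lithium hydroxide, [Li+].[OH-]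
Why: Saponification of the methyl ester frees the C7 acid, and the tertiary silyl ether is stable to hydroxide and to the brief mildly acidic work-up.

Step 12
Reactants: 16 C7 carboxylic acid
Product: 17 Se-phenyl selenoester (radical precursor)
Conditions: PhSeSePh, PBu3, CH2Cl2, rt
Reagents that add atoms: diphenyl diselenide, c1ccc(cc1)[Se][Se]c1ccccc1
Why: In this phosphine-mediated selenoesterification the selenophosphonium salt turns the carboxylate into an acyloxyphosphonium ion that benzeneselenolate intercepts under neutral conditions, sparing the silyl ether and the cyclobutene.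

Step 13
Reactants: 17 Se-phenyl selenoester
Product: 20 tetracyclic C7 ketone (13-OTES), via acyl radical 18 (not isolated), via cyclobutyl radical 19 (not isolated)
Conditions: (Me3Si)3SiH (1.5 equiv) and AIBN (0.3 equiv) added by syringe pump over several hours to 17 (0.005 M) in degassed benzene, reflux
Reagents that add atoms: none
Why: The silyl radical abstracts PhSe from 17 to give the primary-alkyl acyl radical 18, which loses CO only slowly and, since the silane is a modest hydrogen donor kept dilute, should live long enough to cyclise. The closest known reaction type is the reductive cyclisation of acyl radicals from phenyl selenoesters onto unactivated alkenes, helped here by release of cyclobutene strain. Ring B (C5–C6–C7–C8–C9–C10) closes in the 6-exo-trig mode by C7–C8 bond formation, and the secondary cyclobutyl radical 19 at C15 takes hydrogen from the silane and carries the chain. The one new stereocentre, C8, is controlled by C9: the tether hangs from C10 on the convex face of the bicycloheptene, so C7 can reach only that face of C8, which gives the cis ring B/cyclobutane fusion and pushes C17 to the concave (β) side. The step needs exo attack at methyl-bearing C8 rather than 7-endo attack at C15, and this is secured because attack at C15 would bridge the 1,3-positions of the four-membered ring into a strained bicyclo[4.1.1]octane that the four-atom tether C10–C5–C6–C7 can hardly reach. C5, C9, C10, C13 and C14 are spectators and the silyl ether is inert to the chain carriers.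

Step 14
Reactants: 20 tetracyclic C7 ketone
Product: 22 6α-hydroxy-7-ketone, via potassium enolate 21 (not isolated)
Conditions: KN(SiMe3)2, THF, −78 to −40 °C; 2-(phenylsulfonyl)-3-phenyloxaziridine, −78 °C; AcOH quench
Reagents that add atoms: 2-(phenylsulfonyl)-3-phenyloxaziridine, O=S(=O)(N1OC1c1ccccc1)c1ccccc1
Why: In this enolate oxidation with an N-sulfonyloxaziridine C8 is quaternary, so only the C6 enolate can form, and the bulky oxidant comes from the α face because the β face is roofed by the methyls C17, C19 and C20, giving the equatorial 6α-alcohol.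

Step 15
Reactants: 22 6α-hydroxy-7-ketone
Product: 23 6,7-dione
Conditions: Dess–Martin periodinane, NaHCO3, CH2Cl2, 0 °C; filtered through Celite and used at once without chromatography
Reagents that add atoms: none
Why: Dess–Martin oxidation of the α-ketol under buffered, nearly neutral conditions gives the α-diketone while keeping acid- or base-catalysed enolisation toward C5 slow, which is why 23 is carried on directly.

Step 16
Reactants: 23 6,7-dione
Product: 24 6β-hydroxy-7-ketone
Conditions: LiAlH(Ot-Bu)3 (1.1 equiv), THF, −78 °C; aqueous work-up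
Reagents that add atoms: none
Why: Under steric approach control the bulky hydride should choose the C6 carbonyl of the activated α-diketone, because C7 sits next to quaternary C8 and is screened by C14 below and C17 above, and with the β face closed by three methyls it delivers hydrogen from the α face to give the axial 6β-alcohol.

Step 17
Reactants: 24 6β-hydroxy-7-ketone
Product: 25 6β-acetate (13-OTES)
Conditions: Ac2O, DMAP, pyridine, 40 °C
Reagents that add atoms: acetic anhydride, CC(=O)OC(C)=O
Why: DMAP-catalysed acylation proceeds with retention at C6, the crowded axial hydroxyl needing the acylpyridinium reagent and gentle warming, while the C13 oxygen is still silylated and H6α lies near the carbonyl plane and is poorly aligned for base-induced epimerisation.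

Step 18
Reactants: 25 6β-acetate (13-OTES)
Product: 26 target CNP0330581.1
Conditions: HF·pyridine, THF/pyridine, 0 °C to rt
Reagents that add atoms: none
Why: Fluoride-driven cleavage of the tertiary triethylsilyl ether under buffered conditions leaves the acetate, the ketone and the cyclobutane untouched and changes no stereocentre.

## Compound list

1 | (−)-sclareol, (13R)-labd-14-ene-8α,13-diol | C[C@]12CCCC(C)(C)[C@@H]1CC[C@@](C)(O)[C@@H]2CC[C@@](C)(O)C=C | starting material
2 | 8α-hydroxy-14,15-dinorlabdan-13-one | C[C@]12CCCC(C)(C)[C@@H]1CC[C@@](C)(O)[C@@H]2CCC(C)=O | intermediate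
3 | 14,15-dinorlabd-8(9)-en-13-one | C[C@]12CCCC(C)(C)[C@@H]1CCC(C)=C2CCC(C)=O | intermediate
4 | 14,15-dinorlabd-8(9)-ene-7,13-dione | C[C@]12CCCC(C)(C)[C@@H]1CC(=O)C(C)=C2CCC(C)=O | intermediate
5 | seco-tetraketone: ring A (5α-H, 10β-CH3) with CH2C(O)C(O)CH3 on C5 and 4-oxopentanoyl on C10 | CC(=O)C(=O)C[C@H]1C(C)(C)CCC[C@]1(C)C(=O)CCC(C)=O | intermediate
6 | diketo acid: [2,6,6-trimethyl-2-(4-oxopentanoyl)cyclohexyl]acetic acid, side chains trans (5α-H, 10β-CH3) | OC(=O)C[C@H]1C(C)(C)CCC[C@]1(C)C(=O)CCC(C)=O | intermediate
7 | aldol adduct: 3-hydroxy-3-(ring A)cyclopentanone acid, C9 carbinol configuration irrelevant | OC(=O)C[C@H]1C(C)(C)CCC[C@]1(C)C1(O)CCC(=O)C1 | intermediate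
8 | cyclopentenone acid: [2,6,6-trimethyl-2-(3-oxocyclopent-1-enyl)cyclohexyl]acetic acid | OC(=O)C[C@H]1C(C)(C)CCC[C@]1(C)C1=CC(=O)CC1 | intermediate
9 | methyl ester of 8 | COC(=O)C[C@H]1C(C)(C)CCC[C@]1(C)C1=CC(=O)CC1 | intermediate
10 | propyne | CC#C | starting material
11 | photoadduct: methyl [2,6,6-trimethyl-2-(6-methyl-2-oxobicyclo[3.2.0]hept-6-en-5-yl)cyclohexyl]acetate, cis-fused, H14 cis to C10 | COC(=O)C[C@H]1C(C)(C)CCC[C@]1(C)[C@]12CCC(=O)[C@H]1C=C2C | intermediate
12 | C13 methylidene analogue of 11 | COC(=O)C[C@H]1C(C)(C)CCC[C@]1(C)[C@]12CCC(=C)[C@H]1C=C2C | intermediate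
13 | C13 tertiary hydroperoxide (OOH exo) | COC(=O)C[C@H]1C(C)(C)CCC[C@]1(C)[C@]12CC[C@](C)(OO)[C@H]1C=C2C | intermediate
14 | C13 tertiary alcohol (OH exo, cis to H14; CH3 endo) | COC(=O)C[C@H]1C(C)(C)CCC[C@]1(C)[C@]12CC[C@](C)(O)[C@H]1C=C2C | intermediate
15 | C13 triethylsilyl ether, methyl ester | COC(=O)C[C@H]1C(C)(C)CCC[C@]1(C)[C@]12CC[C@](C)(O[Si](CC)(CC)CC)[C@H]1C=C2C | intermediate
16 | C7 carboxylic acid, 13-OTES | OC(=O)C[C@H]1C(C)(C)CCC[C@]1(C)[C@]12CC[C@](C)(O[Si](CC)(CC)CC)[C@H]1C=C2C | intermediate
17 | Se-phenyl selenoester, ring A linked at C9 to the methylbicyclo[3.2.0]heptene | O=C([Se]c1ccccc1)C[C@H]1C(C)(C)CCC[C@]1(C)[C@]12CC[C@](C)(O[Si](CC)(CC)CC)[C@H]1C=C2C | intermediate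
18 | C7 acyl radical | O=[C]C[C@H]1C(C)(C)CCC[C@]1(C)[C@]12CC[C@](C)(O[Si](CC)(CC)CC)[C@H]1C=C2C | intermediate
19 | tetracyclic C15 cyclobutyl radical | C1C(=O)[C@@]2(C)[CH][C@H]3[C@@]2(CC[C@]3(C)O[Si](CC)(CC)CC)[C@@]2(C)CCCC(C)(C)[C@H]12 | intermediate
20 | tetracyclic C7 ketone, 13-OTES (8β-CH3; cyclobutane on the α face of ring B) | C1C(=O)[C@@]2(C)C[C@H]3[C@@]2(CC[C@]3(C)O[Si](CC)(CC)CC)[C@@]2(C)CCCC(C)(C)[C@H]12 | intermediate
21 | potassium C6=C7 enolate of 20 | C1=C([O-])[C@@]2(C)C[C@H]3[C@@]2(CC[C@]3(C)O[Si](CC)(CC)CC)[C@@]2(C)CCCC(C)(C)[C@H]12.[K+] | intermediate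
22 | 6α-hydroxy-7-ketone, 13-OTES | O[C@H]1C(=O)[C@@]2(C)C[C@H]3[C@@]2(CC[C@]3(C)O[Si](CC)(CC)CC)[C@@]2(C)CCCC(C)(C)[C@H]12 | intermediate
23 | 6,7-dione, 13-OTES | O=C1C(=O)[C@@]2(C)C[C@H]3[C@@]2(CC[C@]3(C)O[Si](CC)(CC)CC)[C@@]2(C)CCCC(C)(C)[C@H]12 | intermediate
24 | 6β-hydroxy-7-ketone, 13-OTES | O[C@@H]1C(=O)[C@@]2(C)C[C@H]3[C@@]2(CC[C@]3(C)O[Si](CC)(CC)CC)[C@@]2(C)CCCC(C)(C)[C@H]12 | intermediate
25 | 6β-acetoxy-7-ketone, 13-OTES | CC(=O)O[C@@H]1C(=O)[C@@]2(C)C[C@H]3[C@@]2(CC[C@]3(C)O[Si](CC)(CC)CC)[C@@]2(C)CCCC(C)(C)[C@H]12 | intermediate
26 | CNP0330581.1 | CC(=O)O[C@@H]1C(=O)[C@@]2(C)C[C@H]3[C@@]2(CC[C@]3(C)O)[C@@]2(C)CCCC(C)(C)[C@H]12 | target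

## Step count and risks

Total step count: 18. Longest linear sequence: 18 (from 1).

**Step 13 (key step).**
- What may go wrong: hydrogen transfer to the acyl radical before the reactive C9–C10 rotamer is populated; loss of CO at reflux; or sluggish attack on a fully substituted alkene carbon that sits beside two quaternary centres.
- Fallback (same C7–C8 bond, reversed polarity), setting out from 15:
  - i-Bu2AlH in toluene at −78 °C should stop at the C7 aldehyde F1.
  - Fe(acac)3/PhSiH3 in EtOH at 60 °C transfers a hydrogen atom to C15 in the Markovnikov sense. The tertiary C8 radical then adds 6-exo to the aldehyde carbon on the only face the tether allows, giving the tetracyclic 7-alcohol F2, whose C7 configuration does not matter.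
  - Dess–Martin oxidation comes back to the route at 20.

**Step 7.**
- What may go wrong: weak head-to-tail versus head-to-head control; weak facial discrimination across the freely rotating C9–C10 bond; secondary 1,3-acyl shift of the adduct; or intramolecular hydrogen abstraction by the excited enone.
- Fallback, setting out from 9, with the alkyne replaced by 1,1-diethoxyethene. This partner has a strong head-to-tail bias, gives an alkene-free adduct that cannot rearrange photochemically, and is bulkier, so it should feel the C6 screen more.
  - Irradiation should give the cyclobutanone diethyl ketal F3, with the ketal carbon C8 on C9.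
  - Wittig methylenation gives the exocyclic alkene F4.
  - The same Mn(dpm)3/PhSiH3/O2 hydration, now without a competing alkene, gives the tertiary alcohol F5.
  - Pyridinium tosylate in wet acetone frees the hydroxy cyclobutanone F6.
  - Et3SiOTf/2,6-lutidine gives the silyl ether F7.
  - KN(SiMe3)2/PhNTf2 can enolise only toward C15, because C9 is quaternary, and gives the cyclobutenyl triflate F8.
  - MeMgBr with catalytic Fe(acac)3 in THF/NMP at −30 °C installs C17 and comes back to the route at 15.

**Step 16.**
- What may go wrong: tautomerisation of the dione toward C5 before or during reduction, with loss of the C6 carbonyl and of the C5 configuration; competing hydride attack at C7; or over-reduction.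
- Fallback, setting out from 23, letting the tautomerisation run to completion and trapping it:
  - Ac2O, Et3N and DMAP give the diosphenol acetate F9 (6-acetoxy-Δ5-en-7-one).
  - Hydrogenation (H2 under pressure, Rh/Al2O3 or Pd/C, EtOAc) adds both hydrogens to the open α face. This sets 5α-H and 6α-H, hence 6β-OAc, in one syn addition.
  - The sequence comes back to the route at 25 and bypasses 24.

## Further compounds

F1 | step 13 | C7 aldehyde, 13-OTES | O=CC[C@H]1C(C)(C)CCC[C@]1(C)[C@]12CC[C@](C)(O[Si](CC)(CC)CC)[C@H]1C=C2C
F2 | step 13 | tetracyclic 7-alcohol, 13-OTES (C7 undefined) | C1C(O)[C@@]2(C)C[C@H]3[C@@]2(CC[C@]3(C)O[Si](CC)(CC)CC)[C@@]2(C)CCCC(C)(C)[C@H]12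
F3 | step 7 | cyclobutanone diethyl ketal photoadduct (C13 ketone) | COC(=O)C[C@H]1C(C)(C)CCC[C@]1(C)[C@]12CCC(=O)[C@H]1CC2(OCC)OCC
F4 | step 7 | C13 methylidene ketal | COC(=O)C[C@H]1C(C)(C)CCC[C@]1(C)[C@]12CCC(=C)[C@H]1CC2(OCC)OCC
F5 | step 7 | C13 tertiary alcohol ketal (OH exo) | COC(=O)C[C@H]1C(C)(C)CCC[C@]1(C)[C@]12CC[C@](C)(O)[C@H]1CC2(OCC)OCC
F6 | step 7 | hydroxy cyclobutanone (C8 ketone) | COC(=O)C[C@H]1C(C)(C)CCC[C@]1(C)[C@]12CC[C@](C)(O)[C@H]1CC2=O
F7 | step 7 | 13-OTES cyclobutanone | COC(=O)C[C@H]1C(C)(C)CCC[C@]1(C)[C@]12CC[C@](C)(O[Si](CC)(CC)CC)[C@H]1CC2=O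
F8 | step 7 | C8 cyclobutenyl triflate, 13-OTES | COC(=O)C[C@H]1C(C)(C)CCC[C@]1(C)[C@]12CC[C@](C)(O[Si](CC)(CC)CC)[C@H]1C=C2OS(=O)(=O)C(F)(F)F
F9 | step 16 | diosphenol acetate, 6-acetoxy-Δ5-en-7-one, 13-OTES | CC(=O)OC=1C(=O)[C@@]2(C)C[C@H]3[C@@]2(CC[C@]3(C)O[Si](CC)(CC)CC)[C@@]2(C)CCCC(C)(C)C=12
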